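**Strategy.** Ring B (the hydroxy-enedione ring) is first made as an aromatic ring and only later dearomatised. A polyketide-type cascade (intramolecular aldol condensation, vinylogous Dieckmann cyclisation, enolisation) turns an open-chain methyl ketone/β-keto ester carried on ring D into a 2-isopropylresorcinol. It forges the C8–C9 bond (the future bond shared by rings A, B and C) and the C11–C12 bond of ring B, closing rings C and B at once. It exploits the alternating oxygen pattern C14=O/C12–OH around C13 and the fact that C8 and C9 each lie α to a ring-B carbonyl (abietane numbering). Oxidation to the hydroxy-p-quinone and a Diels–Alder reaction with myrcene then build ring A and both quaternary centres.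

Key step: step 8

**Remarks on the chemistry**
- Numbering: C1–C3 (ring D CH2), C4 (CMe2), C5 (ring-fusion CH), C6 (CH bearing the formyl carbon C7), C8 and C9 (quaternary carbons shared by rings A, B, C), C10 (C–CH3), C11 (C=O next to C–OH), C12 (C–OH), C13 (C–iPr), C14 (C=O). Ring A = myrcene-derived cyclohexene, ring B = hydroxy-enedione ring, ring C = cyclopentane, ring D = gem-dimethylcyclohexane.
- Assumption: C6 is formed in step 5 as both epimers and is carried as such through compounds 12 and 14–20; it is equilibrated in step 10, where it becomes α to the aldehyde. The SMILES of these compounds leave C6 open. Compounds 14–16 are drawn as open-chain keto esters (they may sit as cyclic hemiketals) with the labile C13 centre open.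
- Compounds 1, 2, 5, 13 and 22 are taken as commercially available.

**Step 1**
Reactants: 1 2,4,4-trimethylcyclohex-2-en-1-one; 2 vinylmagnesium bromide
Product: 4 [(3S)-2,4,4-trimethyl-3-vinylcyclohex-1-en-1-yl]oxy(trimethyl)silane, via bromomagnesium enolate 3 (not isolated)
Conditions: CuBr·SMe2 (5 mol %), 1-[2-(diphenylphosphino)ferrocenyl]ethyldicyclohexylphosphine (Josiphos type, 6 mol %, enantiomer chosen for 3S), Me3SiCl, t-BuOMe, −78 °C
Reagents that add atoms: chlorotrimethylsilane, C[Si](C)(C)Cl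
Why: Copper-catalysed asymmetric 1,4-addition of a Grignard reagent to a cyclic enone with silyl trapping; the chiral diphosphine–copper complex selects the enone face and sets C5, and silylation fixes the enolate regiochemistry at C10.

**Step 2**
Reactants: 4 [(3S)-2,4,4-trimethyl-3-vinylcyclohex-1-en-1-yl]oxy(trimethyl)silane; 5 1-[(triisopropylsilyl)ethynyl]-1,2-benziodoxol-3(1H)-one
Product: 7 (2S,3S)-2,4,4-trimethyl-2-[(triisopropylsilyl)ethynyl]-3-vinylcyclohexan-1-one, via lithium enolate 6 (not isolated)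
Conditions: MeLi, THF, 0 °C; then 5, −78 → 25 °C
Reagents that add atoms: none
Why: Electrophilic α-alkynylation of a regiodefined ketone enolate with an ethynylbenziodoxolone; the electrophile enters anti to the adjacent pseudo-axial vinyl group, which sets the C10 quaternary centre with the alkyne trans and the methyl cis to the C5 substituent.

**Step 3**
Reactants: 7 (2S,3S)-2,4,4-trimethyl-2-[(triisopropylsilyl)ethynyl]-3-vinylcyclohexan-1-one
Product: 9 triisopropyl{[(1S,2S)-1,3,3-trimethyl-2-vinylcyclohexyl]ethynyl}silane, via tosylhydrazone 8 (not isolated)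
Conditions: TsNHNH2, EtOH, 70 °C; then catecholborane, CHCl3, 0 °C; NaOAc·3H2O, reflux
Reagents that add atoms: none
Why: Reductive deoxygenation of a ketone through its tosylhydrazone (hydride addition, sulfinate loss, N2 extrusion); the mild conditions leave the hindered silylalkyne and the vinyl group alone and touch no stereocentre.

**Step 4**
Reactants: 9 triisopropyl{[(1S,2S)-1,3,3-trimethyl-2-vinylcyclohexyl]ethynyl}silane
Product: 11 3-{(1S,2S)-2,6,6-trimethyl-2-[(triisopropylsilyl)ethynyl]cyclohexyl}cyclobutan-1-one, via cyclobutaniminium triflate 10 (not isolated)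
Conditions: N,N-dimethylacetamide, Tf2O, 2,4,6-collidine, ClCH2CH2Cl, 80 °C; then aq. NaHCO3
Reagents that add atoms: N,N-dimethylacetamide, CC(=O)N(C)C; water, O
Why: Keteniminium–alkene [2+2] cycloaddition (Ghosez) and hydrolysis give the 3-substituted cyclobutanone from the terminal alkene; the doubly shielded silylalkyne does not compete and the new carbon C6 is not yet stereogenic.

**Step 5**
Reactants: 11 3-{(1S,2S)-2,6,6-trimethyl-2-[(triisopropylsilyl)ethynyl]cyclohexyl}cyclobutan-1-one
Product: 12 4-{(1S,2S)-2,6,6-trimethyl-2-[(triisopropylsilyl)ethynyl]cyclohexyl}oxolan-2-one (both epimers at the lactone carbon C-4)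
Conditions: m-CPBA, NaHCO3, CH2Cl2, 0 → 25 °C
Reagents that add atoms: 3-chloroperoxybenzoic acid, OOC(=O)c1cccc(Cl)c1
Why: Baeyer–Villiger oxidation of a strained cyclobutanone to the γ-butyrolactone; either methylene may migrate, so C6 forms as both epimers, which converge in step 10.

**Step 6**
Reactants: 12 4-{(1S,2S)-2,6,6-trimethyl-2-[(triisopropylsilyl)ethynyl]cyclohexyl}oxolan-2-one; 13 methyl 3-methylbutanoate
Product: 15 methyl 5-[(1S,2S)-2-ethynyl-2,6,6-trimethylcyclohexyl]-6-hydroxy-3-oxo-2-(propan-2-yl)hexanoate, via silylalkyne keto ester 14 (not isolated)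
Conditions: LDA (3 equiv), 13 (3 equiv), THF, −78 °C; 12, −78 → −40 °C; AcOH; then TBAF, 0 → 25 °C
Reagents that add atoms: none
Why: Claisen acylation of an ester lithium enolate by the lactone gives the δ-hydroxy β-keto ester, and fluoride then cleaves the alkynyl–silicon bond; no stereocentre of the target is touched.

**Step 7**
Reactants: 15 methyl 5-[(1S,2S)-2-ethynyl-2,6,6-trimethylcyclohexyl]-6-hydroxy-3-oxo-2-(propan-2-yl)hexanoate
Product: 16 methyl 5-[(1S,2S)-2-acetyl-2,6,6-trimethylcyclohexyl]-6-hydroxy-3-oxo-2-(propan-2-yl)hexanoate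
Conditions: Ph3PAuNTf2 (2 mol %), H2O, 1,4-dioxane, 60 °C
Reagents that add atoms: water, O
Why: Gold-catalysed Markovnikov hydration of a terminal alkyne gives the methyl ketone; the catalyst is alkyne-selective, so the keto ester and the alcohol survive.

**Step 8 (key step)**
Reactants: 16 methyl 5-[(1S,2S)-2-acetyl-2,6,6-trimethylcyclohexyl]-6-hydroxy-3-oxo-2-(propan-2-yl)hexanoate
Product: 19 (4bS,8aS)-9-(hydroxymethyl)-4b,8,8-trimethyl-2-(propan-2-yl)-4b,5,6,7,8,8a-hexahydro-9H-fluorene-1,3-diol, via acylcyclopentene 17 (not isolated), via enedione 18 (not isolated)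
Conditions: KOt-Bu (3 equiv), t-BuOH/THF, 25 → 75 °C, argon; then 1 M HCl
Reagents that add atoms: none
Why: Under equilibrating base the C8 enolate (γ-carbon of the β-keto ester) adds to the C9 ketone and water is lost to give enone 17; γ-deprotonation of its C11 methyl then gives a dienolate that acylates at the ester carbon C12 with loss of methoxide, and enolisation of dione 18 to the resorcinol makes the sequence irreversible. The closest known reaction types are the base-mediated cyclisation of 1,6-diketones to 1-acylcyclopentenes and the vinylogous Claisen (Dieckmann) aromatisation of polyketide-type keto esters. Ring C closes by a 5-(enolexo)-exo-trig aldol (C8–C9) and ring B by a 6-(enolendo)-exo-trig acylation (C11–C12). No new stereocentre is formed: C5 and C10 are not enolisable, C6 is untouched and the labile C13 centre is erased. The selectivity needed is C8 over the more acidic C13–H and the C11 methyl as the first nucleophile; it is secured because their aldol modes would need seven-membered rings and stay reversible, whereas only the C8→C9 closure can dehydrate and aromatise.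

**Step 9**
Reactants: 19 (4bS,8aS)-9-(hydroxymethyl)-4b,8,8-trimethyl-2-(propan-2-yl)-4b,5,6,7,8,8a-hexahydro-9H-fluorene-1,3-diol
Product: 20 (4bS,8aS)-3-hydroxy-9-(hydroxymethyl)-4b,8,8-trimethyl-2-(propan-2-yl)-4b,5,6,7,8,8a-hexahydro-9H-fluorene-1,4-dione
Conditions: potassium nitrosodisulfonate (KSO3)2NO (2.5 equiv), KH2PO4, acetone/H2O, 0 → 25 °C
Reagents that add atoms: potassium nitrosodisulfonate, [K+].[K+].[O]N(S(=O)(=O)[O-])S(=O)(=O)[O-]
Why: Teuber oxidation: the nitroxyl radical oxidises the phenol at the only free position (C11, para to the C14 hydroxyl) to give the 2-hydroxy-1,4-benzoquinone, and the primary alcohol is inert.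

**Step 10**
Reactants: 20 (4bS,8aS)-3-hydroxy-9-(hydroxymethyl)-4b,8,8-trimethyl-2-(propan-2-yl)-4b,5,6,7,8,8a-hexahydro-9H-fluorene-1,4-dione
Product: 21 (4bS,8aS,9R)-3-hydroxy-4b,8,8-trimethyl-1,4-dioxo-2-(propan-2-yl)-4b,5,6,7,8,8a-hexahydro-9H-fluorene-9-carbaldehyde
Conditions: Dess–Martin periodinane, CH2Cl2, 0 → 25 °C; then i-Pr2NEt (0.1 equiv), 25 °C
Reagents that add atoms: none
Why: Dess–Martin oxidation gives the aldehyde, and the C6–H (now α to the formyl group and vinylogous to the quinone) is equilibrated by the amine to the more stable epimer with CHO cis to H-5 and away from C4, so both epimers converge.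

**Step 11**
Reactants: 21 (4bS,8aS,9R)-3-hydroxy-4b,8,8-trimethyl-1,4-dioxo-2-(propan-2-yl)-4b,5,6,7,8,8a-hexahydro-9H-fluorene-9-carbaldehyde; 22 myrcene (7-methyl-3-methylideneocta-1,6-diene)
Product: 25 target CNP0239256.1, via silyloxyquinone 23 (not isolated), via silylated cycloadduct 24 (not isolated)
Conditions: N,O-bis(trimethylsilyl)acetamide (1.1 equiv), CH2Cl2, 25 °C; then 22 (5 equiv), Er(fod)3 (20 mol %; fod = 6,6,7,7,8,8,8-heptafluoro-2,2-dimethyl-3,5-octanedionate), 25 → 40 °C; then citric acid, MeOH/H2O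
Reagents that add atoms: none
Why: Lewis-acid-promoted Diels–Alder reaction of a quinone with a 2-substituted diene: transient O-silylation removes the O–H···O=C11 hydrogen bond and blocks O,O-chelation, so the lanthanide should bind the more basic vinylogous-ester carbonyl C14=O (helped by the formyl oxygen), which makes C9 the electrophilic terminus for the diene CH2 next to its substituted carbon (the regiochemical reversal known for alkoxyquinones under monodentate Lewis acids), while the diene adds anti to the C10 methyl to set C8 and C9, and work-up frees the enol.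

**Compound list**
1 | 2,4,4-trimethylcyclohex-2-en-1-one | CC1=CC(C)(C)CCC1=O | starting material
2 | vinylmagnesium bromide | C=C[Mg]Br | starting material
3 | bromomagnesium enolate of (3S)-2,4,4-trimethyl-3-vinylcyclohexanone | Br[Mg]OC1=C(C)[C@@H](C=C)C(C)(C)CC1 | intermediate (not isolated)
4 | [(3S)-2,4,4-trimethyl-3-vinylcyclohex-1-en-1-yl]oxy(trimethyl)silane | C=C[C@@H]1C(C)=C(O[Si](C)(C)C)CCC1(C)C | intermediate
5 | 1-[(triisopropylsilyl)ethynyl]-1,2-benziodoxol-3(1H)-one | CC(C)[Si](C(C)C)(C(C)C)C#CI1OC(=O)c2ccccc12 | starting material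
6 | lithium enolate of (3S)-2,4,4-trimethyl-3-vinylcyclohexanone | [Li]OC1=C(C)[C@@H](C=C)C(C)(C)CC1 | intermediate (not isolated)
7 | (2S,3S)-2,4,4-trimethyl-2-[(triisopropylsilyl)ethynyl]-3-vinylcyclohexan-1-one | CC(C)[Si](C(C)C)(C(C)C)C#C[C@@]1(C)C(=O)CCC(C)(C)[C@@H]1C=C | intermediate
8 | tosylhydrazone of 7 | CC(C)[Si](C(C)C)(C(C)C)C#C[C@@]1(C)C(=NNS(=O)(=O)c2ccc(C)cc2)CCC(C)(C)[C@@H]1C=C | intermediate (not isolated)
9 | triisopropyl{[(1S,2S)-1,3,3-trimethyl-2-vinylcyclohexyl]ethynyl}silane | CC(C)[Si](C(C)C)(C(C)C)C#C[C@@]1(C)CCCC(C)(C)[C@@H]1C=C | intermediate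
10 | N,N-dimethylcyclobutaniminium triflate from 9 | CC(C)[Si](C(C)C)(C(C)C)C#C[C@@]1(C)CCCC(C)(C)[C@@H]1C1CC(=[N+](C)C)C1.[O-]S(=O)(=O)C(F)(F)F | intermediate (not isolated)
11 | 3-{(1S,2S)-2,6,6-trimethyl-2-[(triisopropylsilyl)ethynyl]cyclohexyl}cyclobutan-1-one | CC(C)[Si](C(C)C)(C(C)C)C#C[C@@]1(C)CCCC(C)(C)[C@@H]1C1CC(=O)C1 | intermediate
12 | 4-{(1S,2S)-2,6,6-trimethyl-2-[(triisopropylsilyl)ethynyl]cyclohexyl}oxolan-2-one, both epimers at the future C6 | CC(C)[Si](C(C)C)(C(C)C)C#C[C@@]1(C)CCCC(C)(C)[C@@H]1C1COC(=O)C1 | intermediate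
13 | methyl 3-methylbutanoate | COC(=O)CC(C)C | starting material
14 | methyl 6-hydroxy-3-oxo-2-(propan-2-yl)-5-{(1S,2S)-2,6,6-trimethyl-2-[(triisopropylsilyl)ethynyl]cyclohexyl}hexanoate | CC(C)[Si](C(C)C)(C(C)C)C#C[C@@]1(C)CCCC(C)(C)[C@@H]1C(CO)CC(=O)C(C(C)C)C(=O)OC | intermediate (not isolated)
15 | methyl 5-[(1S,2S)-2-ethynyl-2,6,6-trimethylcyclohexyl]-6-hydroxy-3-oxo-2-(propan-2-yl)hexanoate | C#C[C@@]1(C)CCCC(C)(C)[C@@H]1C(CO)CC(=O)C(C(C)C)C(=O)OC | intermediate
16 | methyl 5-[(1S,2S)-2-acetyl-2,6,6-trimethylcyclohexyl]-6-hydroxy-3-oxo-2-(propan-2-yl)hexanoate | CC(=O)[C@@]1(C)CCCC(C)(C)[C@@H]1C(CO)CC(=O)C(C(C)C)C(=O)OC | intermediate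
17 | acylcyclopentene (aldol condensation product, C8=C9) | COC(=O)C(C(C)C)C(=O)C1=C(C)[C@@]2(C)CCCC(C)(C)[C@@H]2C1CO | intermediate (not isolated)
18 | cyclohexenedione (Claisen product before enolisation) | OCC1C2=C(CC(=O)C(C(C)C)C2=O)[C@@]2(C)CCCC(C)(C)[C@@H]21 | intermediate (not isolated)
19 | (4bS,8aS)-9-(hydroxymethyl)-4b,8,8-trimethyl-2-(propan-2-yl)-4b,5,6,7,8,8a-hexahydro-9H-fluorene-1,3-diol | OCC1c2c(O)c(C(C)C)c(O)cc2[C@@]2(C)CCCC(C)(C)[C@@H]21 | intermediate
20 | (4bS,8aS)-3-hydroxy-9-(hydroxymethyl)-4b,8,8-trimethyl-2-(propan-2-yl)-4b,5,6,7,8,8a-hexahydro-9H-fluorene-1,4-dione | OCC1C2=C(C(=O)C(O)=C(C(C)C)C2=O)[C@@]2(C)CCCC(C)(C)[C@@H]21 | intermediate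
21 | (4bS,8aS,9R)-3-hydroxy-4b,8,8-trimethyl-1,4-dioxo-2-(propan-2-yl)-4b,5,6,7,8,8a-hexahydro-9H-fluorene-9-carbaldehyde | O=C[C@H]1C2=C(C(=O)C(O)=C(C(C)C)C2=O)[C@@]2(C)CCCC(C)(C)[C@@H]21 | intermediate
22 | myrcene (7-methyl-3-methylideneocta-1,6-diene) | CC(C)=CCCC(=C)C=C | starting material
23 | O-trimethylsilyl ether of 21 | O=C[C@H]1C2=C(C(=O)C(O[Si](C)(C)C)=C(C(C)C)C2=O)[C@@]2(C)CCCC(C)(C)[C@@H]21 | intermediate (not isolated)
24 | O-trimethylsilyl ether of the target | CC(C)=CCCC1=CC[C@@]23C(=O)C(C(C)C)=C(O[Si](C)(C)C)C(=O)[C@]2(C1)[C@@]1(C)CCCC(C)(C)[C@@H]1[C@H]3C=O | intermediate (not isolated)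
25 | CNP0239256.1 | CC(C)=CCCC1=CC[C@@]23C(=O)C(C(C)C)=C(O)C(=O)[C@]2(C1)[C@@]1(C)CCCC(C)(C)[C@@H]1[C@H]3C=O | target

**Total step count:** 11. **Longest linear sequence:** 11 steps (1 → 25).

**Steps most likely to fail**

1. Step 8 (key step). Unproductive enolisation at the doubly activated C13–H may starve the C8 enolate, and the hindered C9 ketone may resist aldol addition, so that cleavage of the keto ester outruns ring closure. Fallback, from 15 back to 19, forming the same two bonds by a cycloaddition: 15 would be silylated (Me3SiCl/Et3N, then LDA/Me3SiCl) to the 1-methoxy-1,3-bis(trimethylsilyloxy)diene F1, in which the alcohol and the alkyne terminus are silylated as well. Heating (mesitylene, about 160 °C) should bring about an intramolecular Diels–Alder reaction of the C8=C14–C13=C12 diene with the C9≡C11 alkyne, closing C8–C9 and C11–C12 in one operation. Loss of methanol then gives the persilylated arene F2, from which CF3CO2H/MeOH removes the O-silyl groups and the aryl silane (ipso-protodesilylation) to return to 19.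

2. Step 11. The diene's nucleophilic CH2 may bond to C8 instead of C9 (the intrinsic polarisation of a hydroxyquinone), or the diene may attack the face syn to the C10 methyl. Fallback, from 20 to 25, with a covalent protecting group and a strong monodentate Lewis acid: O-methylation of 20 with trimethylsilyldiazomethane would give the 2-methoxyquinone alcohol F3. Dess–Martin oxidation with amine equilibration gives the methoxyquinone aldehyde F4. BF3·OEt2 and myrcene 22 (CH2Cl2, −78 → −30 °C) exploit the known Lewis-acid reversal of alkoxyquinone regiochemistry and give the methyl ether of the target F5. Hydrolysis of the vinylogous ester (aq. LiOH, THF) returns to 25.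

3. Step 1. Conversion or enantio-induction may be poor at the neopentyl β-carbon of an α-methyl enone. Fallback, from 2 back to 4, as a three-component coupling on the benchmark acceptor class: the same copper/ferrocenyl-diphosphine 1,4-addition of 2 to the α-unsubstituted enone 4,4-dimethylcyclohex-2-en-1-one F6, with the magnesium enolate trapped by MeI (DMPU), would give (2R,3R)-2,4,4-trimethyl-3-vinylcyclohexan-1-one F7. Thermodynamic silylation (Me3SiCl, NaI, Et3N, MeCN) then gives the tetrasubstituted enol silane 4.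

**Further compounds**
F1 | step 8 | methyl-ketene-acetal diene: 1-methoxy-1,3-bis(trimethylsilyloxy)diene of 15 with O- and C(alkyne)-trimethylsilyl groups | C[Si](C)(C)C#C[C@@]1(C)CCCC(C)(C)[C@@H]1C(CO[Si](C)(C)C)/C=C(\O[Si](C)(C)C)C(C(C)C)=C(OC)O[Si](C)(C)C
F2 | step 8 | 4-trimethylsilyl tris(trimethylsilyl) ether of 19 | C[Si](C)(C)OCC1c2c(O[Si](C)(C)C)c(C(C)C)c(O[Si](C)(C)C)c([Si](C)(C)C)c2[C@@]2(C)CCCC(C)(C)[C@@H]21
F3 | step 11 | (4bS,8aS)-9-(hydroxymethyl)-3-methoxy-4b,8,8-trimethyl-2-(propan-2-yl)-4b,5,6,7,8,8a-hexahydro-9H-fluorene-1,4-dione | OCC1C2=C(C(=O)C(OC)=C(C(C)C)C2=O)[C@@]2(C)CCCC(C)(C)[C@@H]21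
F4 | step 11 | (4bS,8aS,9R)-3-methoxy-4b,8,8-trimethyl-1,4-dioxo-2-(propan-2-yl)-4b,5,6,7,8,8a-hexahydro-9H-fluorene-9-carbaldehyde | O=C[C@H]1C2=C(C(=O)C(OC)=C(C(C)C)C2=O)[C@@]2(C)CCCC(C)(C)[C@@H]21
F5 | step 11 | O-methyl ether of the target | CC(C)=CCCC1=CC[C@@]23C(=O)C(C(C)C)=C(OC)C(=O)[C@]2(C1)[C@@]1(C)CCCC(C)(C)[C@@H]1[C@H]3C=O
F6 | step 1 | 4,4-dimethylcyclohex-2-en-1-one | CC1(C)CCC(=O)C=C1
F7 | step 1 | (2R,3R)-2,4,4-trimethyl-3-vinylcyclohexan-1-one | C[C@H]1C(=O)CCC(C)(C)[C@@H]1C=C
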